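**Plan**
1. Retrosynthesis: the two dioxane C–O bonds (O2′–C3, O3′–C4) are cut first, giving pristimerin and the ortho-quinone of a Δ6 catechol. Both come from one pentacycle, whose ring D is then cut at C13–C18 and C16–C17.
2. Enabling feature: ring D meets ring C only at C13/C14 and ring E only at C17/C18, with the C17 methyl and H-18 cis. A ring C enol silane (C12 oxygen, C14 iodoethyl arm) and a ring E enone (C22 carbonyl) therefore map onto a conjugate addition–alkylation.
3. Forward: ring A → tetralone (ring B) → ring C by asymmetric Michael/aldol annulation → B/C-cis, quaternary C14, C12 enol silane; ring E by Birch reductive methylation; ring D in the key step.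
4. End game: both carbonyls are removed, ring B is dehydrogenated, the catechol is freed and oxidised to the ortho-quinone, part of the quinone is tautomerised to pristimerin, and the two are joined by a hetero-Diels–Alder reaction.
5. Stereochemistry: C9 from the (S)-1-phenylethylamine imine; H-8 from syn hydrogenation; C14 from convex-face methylation; C20 by resolution; C13, C18, C17 by substrate control in the key step; C3/C4 by cycloaddition anti to the C9 methyl.

Key step: step 20

**Remarks on the chemistry**
- Locants are those of the friedelane skeleton of the finished halves (ring C = C8, C9, C11–C14; arm = C15, C16; ring E = C17–C22). β is the face of the C9 methyl group.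
- The aromatic half of the target carries H-8 on the β face (B/C cis). All ring A, B, C intermediates are built in that series; the same relationship steers the key step.
- In step 2 whichever enantiomer of 1-phenylethylamine forms the less soluble salt with the (S)-acid 6 is used.
- In 26 (C14) and in 30–32 (C12, C13) the drawn configuration is the expected major one; these centres are planarised later.
- The ortho-quinone 41 is handled only as a cold filtered solution and is not stored. Step 26 is run in two batches: the first is taken on to 42 in step 27, the second is prepared just before step 28.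

**Route**

Step 1
Reactants: 1 3-methoxy-4-methylbenzoic acid
Product: 3 rac-1,4-dimethyl-5-oxocyclohex-3-ene-1-carboxylic acid, via dienol ether acid 2 (not isolated)
Conditions: Li, NH3(l)/THF, −78 °C; MeI; then 2 M HCl, THF, 50 °C
Reagents that add atoms: methyl iodide CI; water O
Why: Birch reductive alkylation methylates the carboxylate-stabilised C1 carbanion, and acid hydrolysis of the enol ether with migration of the remaining double bond into conjugation should give the enone, with C1 (later C20) formed racemic.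

Step 2
Reactants: 3 rac-1,4-dimethyl-5-oxocyclohex-3-ene-1-carboxylic acid; 4 1-phenylethylamine (the enantiomer that delivers the (S)-acid)
Product: 5 1-phenylethylammonium (S)-1,4-dimethyl-5-oxocyclohex-3-ene-1-carboxylate
Conditions: 4 (1.0 equiv), acetone, 56 → 4 °C, recrystallise to constant rotation
Reagents that add atoms: none
Why: Classical resolution by diastereomeric salt crystallisation selects the (S)-acid, so C20 is fixed by selection.

Step 3
Reactants: 5 1-phenylethylammonium (S)-carboxylate
Product: 7 methyl (S)-1,4-dimethyl-5-oxocyclohex-3-ene-1-carboxylate (ring E enone), via (S)-acid 6 (not isolated)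
Conditions: 1 M HCl, EtOAc; then MeI, K2CO3, DMF, 25 °C
Reagents that add atoms: methyl iodide CI
Why: Carboxylate O-alkylation esterifies the hindered acid without touching the quaternary centre, which has no acidic hydrogen.

Step 4
Reactants: 8 2,3-dimethoxytoluene; 9 succinic anhydride
Product: 10 4-(3,4-dimethoxy-2-methylphenyl)-4-oxobutanoic acid
Conditions: AlCl3, CH2Cl2, 0 → 25 °C
Reagents that add atoms: none
Why: Friedel–Crafts acylation should occur para to the unhindered, coplanar methoxy group, which is the position next to the methyl group.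

Step 5
Reactants: 10 keto acid
Product: 11 4-(3,4-dimethoxy-2-methylphenyl)butanoic acid
Conditions: H2 (3 atm), Pd/C, AcOH, HClO4 (cat.), 50 °C
Reagents that add atoms: none
Why: Catalytic hydrogenolysis of an electron-rich aryl ketone to the methylene is the standard second stage of a Haworth tetralone synthesis.

Step 6
Reactants: 11 arylbutanoic acid
Product: 12 6,7-dimethoxy-5-methyl-3,4-dihydronaphthalen-1(2H)-one
Conditions: P2O5/MeSO3H, 40 °C
Reagents that add atoms: none
Why: Intramolecular Friedel–Crafts acylation can only close at the single free ortho position, forming ring B.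

Step 7
Reactants: 12 tetralone
Product: 14 6,7-dimethoxy-4,8-dimethyl-1,2-dihydronaphthalene, via tertiary alcohol 13 (not isolated)
Conditions: MeMgBr, THF, 0 °C; H2O; then TsOH (cat.), toluene, 80 °C
Reagents that add atoms: methylmagnesium bromide C[Mg]Br
Why: Grignard addition followed by acid-catalysed dehydration of the benzylic tertiary alcohol gives the conjugated styrene and introduces the future C9 methyl.

Step 8
Reactants: 14 dihydronaphthalene
Product: 16 rac-6,7-dimethoxy-1,5-dimethyl-3,4-dihydronaphthalen-2(1H)-one, via epoxide 15 (not isolated)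
Conditions: mCPBA, NaHCO3, CH2Cl2, 0 °C; then TsOH (cat.), benzene, 25 °C
Reagents that add atoms: 3-chloroperbenzoic acid OOC(=O)c1cccc(Cl)c1
Why: Epoxidation and Meinwald rearrangement (opening at the benzylic tertiary carbon, 1,2-hydride shift) is the classical route to a 1-methyl-2-tetralone.

Step 9
Reactants: 17 methyl 4-chloro-4-oxobutanoate; 18 ethylene
Product: 20 methyl 4-oxohex-5-enoate, via chloroethyl ketone 19 (not isolated)
Conditions: ethylene, AlCl3, CH2Cl2, 0 °C; then Et3N, Et2O, 25 °C
Reagents that add atoms: none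
Why: Friedel–Crafts acylation of ethylene gives a β-chloroethyl ketone, and E1cB loss of HCl gives the vinyl ketone that already carries the future C15–C16 arm as an ester.

Step 10
Reactants: 16 rac-1-methyl-2-tetralone; 20 methyl 4-oxohex-5-enoate; 21 (S)-1-phenylethylamine
Product: 24 methyl 6-[(1S)-6,7-dimethoxy-1,5-dimethyl-2-oxo-1,2,3,4-tetrahydronaphthalen-1-yl]-4-oxohexanoate, via imine 22 (not isolated), via adduct imine 23 (not isolated)
Conditions: 21, TsOH (cat.), toluene, reflux (−H2O); 20, THF, 40 °C; then AcOH/H2O, 25 °C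
Reagents that add atoms: water O
Why: In this d'Angelo deracemising Michael addition the aryl-conjugated secondary enamine tautomer adds to the enone through a chair-like aza-ene transition state on the face anti to the phenyl group, which should set quaternary C9 as 1S.

Step 11
Reactants: 24 diketo ester
Product: 25 methyl 2-[(4aR)-6,7-dimethoxy-4a,8-dimethyl-2-oxo-2,3,4,4a,9,10-hexahydrophenanthren-1-yl]acetate (C13 ketone, C14=C8)
Conditions: NaOMe, MeOH, 25 → 60 °C
Reagents that add atoms: none
Why: Intramolecular aldol condensation (second half of a Robinson annulation) closes ring C through C14–C8, the only six-membered mode, leaving C9 untouched.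

Step 12
Reactants: 25 tricyclic enone
Product: 26 B/C-cis keto ester (8β-H, 9β-CH3, 14β-H; C13 ketone; C14–CH2CO2Me)
Conditions: H2 (1 atm), Pd/C, MeOH, Et3N (trace), 25 °C
Reagents that add atoms: none
Why: Heterogeneous syn hydrogenation of angular-methyl enones of this type in mildly basic medium should deliver hydrogen on the face of the C9 methyl, as with steroidal 4-en-3-ones, setting H-8 β.

Step 13
Reactants: 26 B/C-cis keto ester
Product: 27 B/C-cis keto ester with quaternary C14 (14β-CH3, 14α-CH2CO2Me)
Conditions: KOt-Bu, t-BuOH/THF, 0 °C; MeI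
Reagents that add atoms: methyl iodide CI
Why: Under equilibrating conditions the cis-fused ketone should enolise toward the ring fusion side (C13=C14, the tetrasubstituted enolate), and enolate alkylation on the convex β face places the methyl cis to H-8 and the C9 methyl.

Step 14
Reactants: 27 ketone
Product: 28 C13 enol triflate (C12=C13)
Conditions: KN(SiMe3)2, THF, −78 °C; PhNTf2, −78 → 0 °C
Reagents that add atoms: N-phenylbis(trifluoromethanesulfonimide) O=S(=O)(N(c1ccccc1)S(=O)(=O)C(F)(F)F)C(F)(F)F
Why: With C14 quaternary the ketone can enolise only toward C12, so enolate O-sulfonylation gives a single vinyl triflate.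

Step 15
Reactants: 28 enol triflate
Product: 29 13-methyl-12-ene ester
Conditions: MeZnCl, Pd(PPh3)4 (cat.), THF, 50 °C
Reagents that add atoms: methylzinc chloride C[Zn]Cl
Why: Negishi cross-coupling of a vinyl triflate tolerates the ester and installs the C13 methyl with the double bond fixed at C12=C13.

Step 16
Reactants: 29 alkene ester
Product: 30 12β,16-diol (13β-H, 13α-CH3)
Conditions: BH3·SMe2 (excess), THF, 0 → 65 °C; then NaOH, H2O2, 0 → 25 °C
Reagents that add atoms: hydrogen peroxide OO
Why: Hydroboration–oxidation places oxygen at the less substituted C12 by syn addition on the face away from the pseudoaxial C14 arm, while refluxing borane also reduces the ester to the C16 alcohol.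

Step 17
Reactants: 30 diol
Product: 31 16-iodo-12β-ol
Conditions: I2, PPh3, imidazole, CH2Cl2, 0 °C
Reagents that add atoms: iodine II
Why: The Appel-type iodination is selective for the primary alcohol over the hindered secondary one.

Step 18
Reactants: 31 iodo alcohol
Product: 32 16-iodo-12-ketone
Conditions: Dess–Martin periodinane, NaHCO3, CH2Cl2, 25 °C
Reagents that add atoms: none
Why: Dess–Martin oxidation is neutral and leaves the primary iodide intact.

Step 19
Reactants: 32 iodo ketone
Product: 33 ring A, B, C enol silane (C12–OSiMe3, C12=C13, 13-CH3, 8β-H, 14β-CH3, 14α-CH2CH2I)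
Conditions: Me3SiCl, NaI, Et3N, MeCN, 25 °C; pentane extraction
Reagents that add atoms: chlorotrimethylsilane C[Si](C)(C)Cl
Why: Silylation with Me3SiI made in the flask equilibrates to the thermodynamic tetrasubstituted enol silane and never generates a free enolate, so the iodoethyl arm is not attacked.

Step 20
Reactants: 33 ring A, B, C enol silane; 7 ring E enone
Product: 35 methyl 2,3-dimethoxy-12,22-dioxo-24-nor-8β-friedela-1,3,5(10)-trien-29-oate, via Michael adduct enol silane 34 (not isolated)
Conditions: 7 (1.5 equiv), Me3SiNTf2 (10 mol %), CH2Cl2, −78 → −40 °C; then Et3N, Bu4N[Ph3SiF2], THF, −40 → 40 °C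
Reagents that add atoms: none
Why: The O-silylated enone is attacked at C18 by C13 of the enol silane and the silyl group is passed on, so the adduct is held as the C17–C22 enol silane 34; fluoride then frees the C17 enolate regiospecifically and it displaces the C16 iodide, the closest known type being a Mukaiyama–Michael addition followed by fluoride-induced alkylation of the derived silyl enol ether (Michael-initiated ring closure). Ring D closes 6-exo-tet. At C13 the B/C-cis half-chair that keeps the C9 and C14 methyls equatorial has the iodoethyl arm pseudoaxial on the α face, so axial attack should come from the β face where only H-8 is syn-axial. At C18 the donor should add anti to the C20 methyl, on the face that carries only the flatter ester group. At C17 the four-atom tether from C18 reaches only one face of the enolate, which gives the cis D/E junction. The step needs C- rather than O-alkylation and no second enolate, and both are secured because C12 stays a neutral ketone while the only enolate is the one released at C17–C22.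

Step 21
Reactants: 35 pentacyclic diketone
Product: 36 12,22-bis(enol triflate) (C11=C12, C21=C22)
Conditions: KN(SiMe3)2 (2.5 equiv), THF, −78 °C; PhNTf2, −78 → 0 °C
Reagents that add atoms: N-phenylbis(trifluoromethanesulfonimide) O=S(=O)(N(c1ccccc1)S(=O)(=O)C(F)(F)F)C(F)(F)F
Why: Each ketone has one quaternary neighbour and can enolise in only one direction, and the ester has no α-hydrogen, so enolate triflation gives one bis-triflate.

Step 22
Reactants: 36 bis(enol triflate)
Product: 37 11,21-diene
Conditions: Pd(OAc)2 (cat.), PPh3, HCO2H, Bu3N, DMF, 60 °C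
Reagents that add atoms: none
Why: Palladium-catalysed formate reduction of vinyl triflates replaces each C–O bond by C–H under conditions that spare the ester and aryl ethers.

Step 23
Reactants: 37 diene
Product: 38 methyl 2,3-dimethoxy-24-nor-8β-friedela-1,3,5(10)-trien-29-oate
Conditions: H2 (3 atm), Pd/C, EtOAc, 25 °C
Reagents that add atoms: none
Why: Catalytic hydrogenation saturates the two cis-disubstituted double bonds, creating no new stereocentre and leaving the arene intact.

Step 24
Reactants: 38 saturated pentacycle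
Product: 39 methyl 2,3-dimethoxy-24-nor-8β-friedela-1,3,5(10),6-tetraen-29-oate
Conditions: DDQ (1.1 equiv), 1,4-dioxane, 80 °C
Reagents that add atoms: none
Why: DDQ dehydrogenation removes hydride from C6 (benzylic, para to the C2 methoxy) and then H-7, giving the styrene; quaternary C9 prevents aromatisation and H-8 is untouched.

Step 25
Reactants: 39 Δ6 dimethyl ether
Product: 40 methyl 2,3-dihydroxy-24-nor-8β-friedela-1,3,5(10),6-tetraen-29-oate
Conditions: BBr3, CH2Cl2, −78 → 0 °C
Reagents that add atoms: none
Why: Lewis-acid cleavage of aryl methyl ethers at low temperature is faster than attack on the hindered tertiary methyl ester.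

Step 26
Reactants: 40 Δ6 catechol
Product: 41 methyl 2,3-dioxo-24-nor-8β-friedela-1(10),4,6-trien-29-oate (ortho-quinone)
Conditions: Ag2O, Na2SO4, Et2O (dilute), 0 °C, dark; filter through Celite, cold filtrate used at once
Reagents that add atoms: none
Why: Dehydrogenation of a catechol by Ag2O in dry ether gives the ortho-quinone under neutral conditions, and with no acid or base present H-8 stays in place, so the C8 configuration is kept.

Step 27
Reactants: 41 ortho-quinone
Product: 42 pristimerin (methyl 3-hydroxy-2-oxo-24-nor-friedela-1(10),3,5,7-tetraen-29-oate)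
Conditions: Et3N (cat.), Et2O (dilute), 0 → 25 °C
Reagents that add atoms: none
Why: Base-catalysed vinylogous enolisation removes H-8, which is conjugated through C6=C7 and C4=C5 to the C3 carbonyl, and reprotonation on O-3 gives the more stable hydroxy quinone methide, with dilution suppressing self-condensation.

Step 28
Reactants: 41 ortho-quinone; 42 pristimerin
Product: 43 CNP0166638.1
Conditions: fresh 41 in Et2O added slowly to 42 (1.2 equiv), CH2Cl2, 4 Å molecular sieves, 0 → 25 °C, dark
Reagents that add atoms: none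
Why: In this inverse-electron-demand hetero-Diels–Alder reaction the O=C–C=O unit of 41 adds across the C3=C4 enol of 42 on the face anti to the C9 methyl, and the nucleophilic C4 should bond first to O3′ so that charge develops on O2′ (the phenoxide para to the styrene unit), which then closes on C3 to give the cis hemiketal.

**Compound list**
1 | 3-methoxy-4-methylbenzoic acid | COc1cc(C(=O)O)ccc1C | starting material
2 | 3-methoxy-1,4-dimethylcyclohexa-2,5-diene-1-carboxylic acid (racemic) | COC1=CC(C)(C(=O)O)C=CC1C | intermediate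
3 | rac-1,4-dimethyl-5-oxocyclohex-3-ene-1-carboxylic acid | CC1=CCC(C)(C(=O)O)CC1=O | intermediate
4 | 1-phenylethylamine (one enantiomer; amine stereochemistry not shown in 4 or 5) | CC(N)c1ccccc1 | starting material
5 | 1-phenylethylammonium (S)-1,4-dimethyl-5-oxocyclohex-3-ene-1-carboxylate | CC([NH3+])c1ccccc1.[O-]C(=O)[C@@]1(C)CC=C(C)C(=O)C1 | intermediate
6 | (S)-1,4-dimethyl-5-oxocyclohex-3-ene-1-carboxylic acid | OC(=O)[C@@]1(C)CC=C(C)C(=O)C1 | intermediate
7 | methyl (S)-1,4-dimethyl-5-oxocyclohex-3-ene-1-carboxylate (ring E enone) | COC(=O)[C@@]1(C)CC=C(C)C(=O)C1 | intermediate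
8 | 2,3-dimethoxytoluene | COc1cccc(C)c1OC | starting material
9 | succinic anhydride | O=C1CCC(=O)O1 | starting material
10 | 4-(3,4-dimethoxy-2-methylphenyl)-4-oxobutanoic acid | COc1ccc(C(=O)CCC(=O)O)c(C)c1OC | intermediate
11 | 4-(3,4-dimethoxy-2-methylphenyl)butanoic acid | COc1ccc(CCCC(=O)O)c(C)c1OC | intermediate
12 | 6,7-dimethoxy-5-methyl-3,4-dihydronaphthalen-1(2H)-one | COc1cc2C(=O)CCCc2c(C)c1OC | intermediate
13 | 6,7-dimethoxy-1,5-dimethyl-1,2,3,4-tetrahydronaphthalen-1-ol | COc1cc2C(C)(O)CCCc2c(C)c1OC | intermediate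
14 | 6,7-dimethoxy-4,8-dimethyl-1,2-dihydronaphthalene | COc1cc2C(C)=CCCc2c(C)c1OC | intermediate
15 | 1,2-epoxy-6,7-dimethoxy-1,5-dimethyl-1,2,3,4-tetrahydronaphthalene | COc1cc2c(c(C)c1OC)CCC1OC21C | intermediate
16 | rac-6,7-dimethoxy-1,5-dimethyl-3,4-dihydronaphthalen-2(1H)-one | COc1cc2C(C)C(=O)CCc2c(C)c1OC | intermediate
17 | methyl 4-chloro-4-oxobutanoate | COC(=O)CCC(Cl)=O | starting material
18 | ethylene | C=C | starting material
19 | methyl 6-chloro-4-oxohexanoate | COC(=O)CCC(=O)CCCl | intermediate
20 | methyl 4-oxohex-5-enoate | COC(=O)CCC(=O)C=C | intermediate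
21 | (S)-1-phenylethylamine | C[C@H](N)c1ccccc1 | starting material
22 | N-[(S)-1-phenylethyl] imine of 16 | COc1cc2c(c(C)c1OC)CCC(=N[C@@H](C)c1ccccc1)C2C | intermediate
23 | N-[(S)-1-phenylethyl] imine of 24 | COc1cc2c(c(C)c1OC)CCC(=N[C@@H](C)c1ccccc1)[C@@]2(C)CCC(=O)CCC(=O)OC | intermediate
24 | methyl 6-[(1S)-6,7-dimethoxy-1,5-dimethyl-2-oxo-1,2,3,4-tetrahydronaphthalen-1-yl]-4-oxohexanoate | COc1cc2c(c(C)c1OC)CCC(=O)[C@@]2(C)CCC(=O)CCC(=O)OC | intermediate
25 | methyl 2-[(4aR)-6,7-dimethoxy-4a,8-dimethyl-2-oxo-2,3,4,4a,9,10-hexahydrophenanthren-1-yl]acetate | COc1cc2c(c(C)c1OC)CCC1=C(CC(=O)OC)C(=O)CC[C@@]21C | intermediate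
26 | B/C-cis keto ester (8β-H, 9β-CH3, 14β-H, C13 ketone, C14–CH2CO2Me) | COc1cc2c(c(C)c1OC)CC[C@H]1[C@@H](CC(=O)OC)C(=O)CC[C@@]21C | intermediate
27 | B/C-cis keto ester with quaternary C14 (14β-CH3, 14α-CH2CO2Me) | COc1cc2c(c(C)c1OC)CC[C@H]1[C@@](C)(CC(=O)OC)C(=O)CC[C@@]21C | intermediate
28 | C13 enol triflate of 27 (C12=C13) | COc1cc2c(c(C)c1OC)CC[C@H]1[C@@](C)(CC(=O)OC)C(OS(=O)(=O)C(F)(F)F)=CC[C@@]21C | intermediate
29 | 13-methyl-12-ene ester | COc1cc2c(c(C)c1OC)CC[C@H]1[C@@](C)(CC(=O)OC)C(C)=CC[C@@]21C | intermediate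
30 | 12β,16-diol (13β-H) | COc1cc2c(c(C)c1OC)CC[C@H]1[C@@](C)(CCO)[C@@H](C)[C@H](O)C[C@@]21C | intermediate
31 | 16-iodo-12β-ol | COc1cc2c(c(C)c1OC)CC[C@H]1[C@@](C)(CCI)[C@@H](C)[C@H](O)C[C@@]21C | intermediate
32 | 16-iodo-12-ketone | COc1cc2c(c(C)c1OC)CC[C@H]1[C@@](C)(CCI)[C@@H](C)C(=O)C[C@@]21C | intermediate
33 | ring A, B, C enol silane (C12–OSiMe3, 8β-H, 14α-iodoethyl) | COc1cc2c(c(C)c1OC)CC[C@@H]3[C@@]2(C)CC(O[Si](C)(C)C)=C(C)[C@]3(C)CCI | intermediate
34 | Michael adduct, C22 trimethylsilyl enol ether (C13–C18 formed, iodide intact) | COc1cc2c(c(C)c1OC)CC[C@@H]3[C@@]2(C)CC(=O)[C@@](C)([C@@H]4C[C@](C)(C(=O)OC)CC(O[Si](C)(C)C)=C4C)[C@]3(C)CCI | intermediate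
35 | methyl 2,3-dimethoxy-12,22-dioxo-24-nor-8β-friedela-1,3,5(10)-trien-29-oate | COc1cc2c(c(C)c1OC)CC[C@@H]3[C@@]2(C)CC(=O)[C@@]4(C)[C@@H]5C[C@](C)(C(=O)OC)CC(=O)[C@]5(C)CC[C@]34C | intermediate
36 | 12,22-bis(enol triflate) of 35 | COc1cc2c(c(C)c1OC)CC[C@@H]3[C@@]2(C)C=C(OS(=O)(=O)C(F)(F)F)[C@@]4(C)[C@@H]5C[C@](C)(C(=O)OC)C=C(OS(=O)(=O)C(F)(F)F)[C@]5(C)CC[C@]34C | intermediate
37 | methyl 2,3-dimethoxy-24-nor-8β-friedela-1,3,5(10),11,21-pentaen-29-oate | COc1cc2c(c(C)c1OC)CC[C@@H]3[C@@]2(C)C=C[C@@]4(C)[C@@H]5C[C@](C)(C(=O)OC)C=C[C@]5(C)CC[C@]34C | intermediate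
38 | methyl 2,3-dimethoxy-24-nor-8β-friedela-1,3,5(10)-trien-29-oate | COc1cc2c(c(C)c1OC)CC[C@@H]3[C@@]2(C)CC[C@@]4(C)[C@@H]5C[C@](C)(C(=O)OC)CC[C@]5(C)CC[C@]34C | intermediate
39 | methyl 2,3-dimethoxy-24-nor-8β-friedela-1,3,5(10),6-tetraen-29-oate | COc1cc2c(c(C)c1OC)C=C[C@@H]3[C@@]2(C)CC[C@@]4(C)[C@@H]5C[C@](C)(C(=O)OC)CC[C@]5(C)CC[C@]34C | intermediate
40 | methyl 2,3-dihydroxy-24-nor-8β-friedela-1,3,5(10),6-tetraen-29-oate | Oc1cc2c(c(C)c1O)C=C[C@@H]3[C@@]2(C)CC[C@@]4(C)[C@@H]5C[C@](C)(C(=O)OC)CC[C@]5(C)CC[C@]34C | intermediate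
41 | methyl 2,3-dioxo-24-nor-8β-friedela-1(10),4,6-trien-29-oate (ortho-quinone) | O=C1C=C2C(=C(C)C1=O)C=C[C@@H]3[C@@]2(C)CC[C@@]4(C)[C@@H]5C[C@](C)(C(=O)OC)CC[C@]5(C)CC[C@]34C | intermediate
42 | pristimerin | O=C1C=C2C(=CC=C3[C@@]2(C)CC[C@@]4(C)[C@@H]5C[C@](C)(C(=O)OC)CC[C@]5(C)CC[C@]34C)C(C)=C1O | intermediate
43 | CNP0166638.1 | COC(=O)[C@]1(C)CC[C@]2(C)CC[C@]3(C)C4=CC=C5C(=CC(=O)[C@@]6(O)Oc7cc8c(c(C)c7O[C@@]56C)C=C[C@@H]5[C@@]8(C)CC[C@@]6(C)[C@@H]7C[C@](C)(C(=O)OC)CC[C@]7(C)CC[C@]56C)[C@]4(C)CC[C@@]3(C)[C@@H]2C1 | target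

**Step count**
Total: 28 steps. Longest linear sequence: 24 steps (steps 4–8 and 10–28, from 2,3-dimethoxytoluene).

**Steps most likely to fail**

Step 20. Two quaternary carbons (C13 beside C14) must be joined to a tertiary one, so the addition may not start, or may occur on the α face of ring C or on the wrong face of ring E. After the addition, ring C must leave its chair to bring C15 and C18 gauche; during that delay the free enolate may take a proton from C11 or C21, or the iodide may be lost by elimination. The fallback separates the two bonds and closes ring D by a reversible aldol addition instead of a substitution. It sets out from 33 and 7. Stoichiometric TiCl4 in CH2Cl2 at −78 °C with hydrolytic work-up gives the diketone iodide F1. Kornblum oxidation (DMSO, NaHCO3, 100 °C) turns the iodide into the keto aldehyde F2. Catalytic KOt-Bu in t-BuOH lets the C17 enolate add to the C16 aldehyde under thermodynamic control, giving the 16-hydroxy pentacycle F3. PhOC(S)Cl/DMAP gives the phenyl thionocarbonate F4, and Bu3SnH/AIBN deoxygenation comes back to the route at 35.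

Step 28. The cycloaddition may proceed with the reversed orientation (O2′ to C4) or on the β face, or the quinone 41 may tautomerise to 42 or condense with itself before it is trapped. The fallback forms the two C–O bonds one at a time so the orientation is fixed by protection. It sets out from 42 and 40. NBS in CH2Cl2 at −20 °C brominates the enol carbon of 42 to give the 4-bromo-2,3-diketone F5. TBSCl/imidazole silylates the less hindered C2′ phenol of 40 to give the mono-silyl ether F6. AgOTf with 2,6-di-tert-butylpyridine ionises F5, and the free O3′ phenol of F6 adds to C4 on the face anti to the C9 methyl, giving the aryl ether F7. Bu4NF then frees O2′, which closes on the C3 ketone as the hemiketal, and the route is rejoined at 43.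

Step 12. Hydrogen may be delivered to the α face, giving the B/C-trans isomer, or the tetrasubstituted double bond may resist reduction. The fallback uses a hydroxyl-directed homogeneous hydrogenation. It sets out from 25. i-Bu2AlH in CH2Cl2 at −78 °C reduces ketone and ester to the allylic diol F8, with hydride expected anti to the C9 methyl (13β-OH). [Ir(cod)(PCy3)(py)]PF6 under H2 in CH2Cl2 delivers hydrogen on the face of the 13β-hydroxyl, giving the B/C-cis saturated diol F9. CrO3/H2SO4 in acetone oxidises both alcohols to the keto acid F10, and MeI/K2CO3 esterification comes back to the route at 26.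

**Further compounds**
F1 | step 20 | Michael adduct diketone iodide (C17–H, C13–C18 formed) | COc1cc2c(c(C)c1OC)CC[C@@H]3[C@@]2(C)CC(=O)[C@@](C)([C@@H]4C[C@](C)(C(=O)OC)CC(=O)C4C)[C@]3(C)CCI
F2 | step 20 | keto aldehyde (C16 aldehyde) | COc1cc2c(c(C)c1OC)CC[C@@H]3[C@@]2(C)CC(=O)[C@@](C)([C@@H]4C[C@](C)(C(=O)OC)CC(=O)C4C)[C@]3(C)CC=O
F3 | step 20 | 16-hydroxy-12,22-diketone pentacycle | COc1cc2c(c(C)c1OC)CC[C@@H]3[C@@]2(C)CC(=O)[C@@]4(C)[C@@H]5C[C@](C)(C(=O)OC)CC(=O)[C@]5(C)C(O)C[C@]34C
F4 | step 20 | 16-O-phenyl thionocarbonate of F3 | COc1cc2c(c(C)c1OC)CC[C@@H]3[C@@]2(C)CC(=O)[C@@]4(C)[C@@H]5C[C@](C)(C(=O)OC)CC(=O)[C@]5(C)C(OC(=S)Oc6ccccc6)C[C@]34C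
F5 | step 28 | 4-bromo-2,3-dioxo derivative of pristimerin | COC(=O)[C@]1(C)CC[C@]2(C)CC[C@]3(C)C4=CC=C5C(=CC(=O)C(=O)C5(C)Br)[C@]4(C)CC[C@@]3(C)[C@@H]2C1
F6 | step 28 | 2′-O-tert-butyldimethylsilyl ether of 40 | CC(C)(C)[Si](C)(C)Oc1cc2c(c(C)c1O)C=C[C@@H]3[C@@]2(C)CC[C@@]4(C)[C@@H]5C[C@](C)(C(=O)OC)CC[C@]5(C)CC[C@]34C
F7 | step 28 | C4–O3′ aryl ether (C3 ketone, 2′-OTBS) | COC(=O)[C@]1(C)CC[C@]2(C)CC[C@]3(C)C4=CC=C5C(=CC(=O)C(=O)[C@@]5(C)Oc6c(O[Si](C)(C)C(C)(C)C)cc7c(c6C)C=C[C@@H]6[C@@]7(C)CC[C@@]8(C)[C@@H]9C[C@](C)(C(=O)OC)CC[C@]9(C)CC[C@]68C)[C@]4(C)CC[C@@]3(C)[C@@H]2C1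
F8 | step 12 | allylic diol (13β-OH, C16–OH, C14=C8) | COc1cc2c(c(C)c1OC)CCC1=C(CCO)[C@H](O)CC[C@@]21C
F9 | step 12 | B/C-cis saturated diol (8β-H, 14β-H, 13β-OH) | COc1cc2c(c(C)c1OC)CC[C@H]1[C@@H](CCO)[C@H](O)CC[C@@]21C
F10 | step 12 | B/C-cis keto acid | COc1cc2c(c(C)c1OC)CC[C@H]1[C@@H](CC(=O)O)C(=O)CC[C@@]21C
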